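**Analysis of the target**

Compound 14 is a diaryl ether of two benzene rings and has no stereocenter. Ring A is a methyl benzoate (ester on A1) with a hydroxyl on A2 that is hydrogen-bonded to the ester carbonyl, a methyl on A4 and the ether oxygen on A6. Ring B carries the ether oxygen on B1, a hydroxymethyl on B2, a methoxy on B4 and a prenyl ether on B6, so three oxygen substituents of three different kinds sit in a 1,2,4 pattern and only B3 and B5 bear hydrogen. The sensitive groups are the aryl prenyl ether (acid, and heat through Claisen rearrangement), the electron-rich benzylic alcohol (acid), and the ring A ester, which lies within reach of any carbanion made next to the ether oxygen. The difficulty is twofold. The central C–O–C unit has three ortho substituents (A1, B2, B6), which makes copper-mediated or SNAr ether formation between two finished rings unattractive. The three ring B oxygens must also be told apart. The plan rests on the oxidation pattern of ring B: B6 and B4 are ketone carbons of a five-carbon chain B1–B6–B5–B4–B3, B2 is the carbonyl carbon of an added acyl unit, and B1 is then an sp3 α-aryloxy methylene on which the ether oxygen can be placed by simple alkylation.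

**Retrosynthetic reasoning**

The benzylic alcohol of 14 is traced to aldehyde 13 and further to dimethyl acetal 12. No skeletal bond is cut. The B2 side-chain carbon is carried at the aldehyde level because the ring construction delivers it that way, and an acetal carbon does not interfere with the enolate chemistry that builds the ring. The forward steps must unmask the acetal without touching the prenyl ether and reduce the aldehyde without touching the ester.

The O–CH2 bond of the prenyl ether of 12 is cut to give phenol 10 and bromide 11. The cut is placed here because the ring construction leaves B6 as the only ring B phenol, whereas the ring A phenol is tied up in a hydrogen bond to the ester. The forward alkylation has to respect that difference.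

Ring B of 10 is opened at B1–B2 and B2–B3. This removes the one carbon (B2) that carries no ring oxygen and leaves enone 5, in which B6 is a ketone, B4 a ketone held as its methyl enol ether, B3 a vinylogous methyl and B1 an α-aryloxy methylene. The two-carbon acyl donor 8 supplies B2 together with its masked formyl substituent. Cutting here, and not at the diaryl ether, turns the hindered aryl–O–aryl bond into an sp3 C–O bond to be made earlier, and it differentiates all three ring B oxygens by origin: B1 from the ether, B4 from the enol ether, B6 from the ketone. The forward step must acylate B1 of 5 selectively, and then close B3 onto the new ketone of the unisolated diketone 9 and aromatize.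

Enone 5 is cut at the O–CH2 bond between ring A and B1, giving the symmetric diphenol 4 and bromo enone 3. Symmetry of 4 removes any regiochemical question, and after the first alkylation the remaining phenol is deactivated by chelation to the ester, so monoalkylation is the natural outcome. Ring A is bought complete, with the ester, the methyl and both oxygens in place.

Bromo enone 3 is traced through silyl dienol ether 2 to enone 1 by removing the bromine from C1. The forward sequence relies on the kinetic preference of β-alkoxy enones for deprotonation on the α' side and on the terminal carbon of the resulting diene being its most nucleophilic position.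

Acyl donor 8 is traced to acid 7 and ester 6. An activated amide is needed because the acylation must be run under mild magnesium and amine conditions, where a plain methyl ester would not react.

**Alternatives that were turned down**

Alternative 1: Ring A is disconnected at A1–A2 and A5–A6.
- Forward step: a Diels–Alder reaction of the ketene bis(silyl) acetal diene A3 with the aryloxypropiolate A2, followed by loss of a silanol, would give the silyl ether A1, and desilylation would give 14.
- For: the polarisation of both partners fixes the regiochemistry, the route is convergent at a late stage, and no phenol has to be differentiated at the end. On that last point it is stronger than the chosen route.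
- Against: the ring-forming step is spent on ring A, which can be purchased fully substituted as 4. Ring B, the hard ring, must first be made as phenol A4 by classical aromatic chemistry. A4 must then be converted into an ynol ether ester at a doubly ortho-substituted oxygen. A2 is a donor–acceptor alkyne and a sluggish dienophile, and the heat it would need brings the prenyl ether of ring B close to Claisen rearrangement into the free B5 position.
- Comparison: the chosen route builds the ring that cannot be bought, keeps every step at or near room temperature, and introduces the prenyl group only after the ring is formed.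

Alternative 2: The O–C(A6) and C(A1)–carboxyl bonds are cut.
- Forward step: the aryne released by fluoride from silyl triflate A6 would be attacked at A6 by the phenoxide of A4, and the A1 aryl anion would be trapped by carbon dioxide A7 to give acid A5. Esterification, removal of the methoxymethyl group and desilylation would follow.
- For: two bonds around ring A form in one operation with no ring synthesis. The alkoxy group of the aryne directs the nucleophile to the distal carbon and stabilises the anion at the proximal one, so the regiochemistry is sound. In convergence this is the strongest of the four plans.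
- Against: the nucleophile is a 2,6-disubstituted phenoxide, a poor partner for an aryne. Proton capture by the aryl anion competes with carboxylation. The prenyl group of A4 is an ideal ene donor towards an aryne. Both A4 and A6 need multistep preparation, and the protecting-group removals at the end require acid in the presence of the prenyl ether.
- Comparison: the chosen route needs no protecting group on either ring and does not depend on a hindered oxygen nucleophile attacking an sp2 carbon.

Alternative 3: Ring B is cut at B5–B6, B3–B4 and B1–B6.
- Forward step: irradiation of diazoketone A9 would give a vinylketene by Wolff rearrangement. [2+2] addition of methoxyethyne A10, ring opening of the cyclobutenone and six-electron electrocyclisation would give phenol A8, with the ether oxygen already on B1, methoxy on B4 and a free B6 phenol.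
- For: it shares the central idea of the chosen route (ether oxygen installed before ring B exists, B6 as the only free phenol). Its ring-forming cascade is pericyclic and irreversible, with no competing oxygen cyclisation, and in that respect it is more secure than the aldol closure chosen here.
- Against: A9 needs a β-aryloxy enone built from a monoprotected derivative of 4, followed by diazo transfer, which is about twice as many steps as the precursor 5. A10 is volatile and unstable. The step is photochemical, and two protecting groups must be removed afterwards under conditions that the prenyl ether tolerates poorly.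
- Comparison: the chosen route reaches its precursor in three steps from catalogue chemicals by ionic chemistry, carries the B4 methoxy in from the start, and delivers the B2 carbon already at a useful oxidation level.

Key step: step 6

Assumption: compounds 1, 4, 6 and 11 are taken as purchased materials, and 1 is the thermodynamically preferred E isomer.

**Route**

Step 1
Reactants: 1 (3E)-4-methoxypent-3-en-2-one
Product: 2 (3E)-4-methoxy-2-(trimethylsilyloxy)penta-1,3-diene
Conditions: LiN(iPr)2, THF, −78 °C; TMSCl, −78 → 0 °C; non-aqueous work-up
Reagents that add atoms: chlorotrimethylsilane, C[Si](C)(C)Cl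
Why: Kinetic deprotonation of a β-alkoxy enone by a lithium amide occurs at the α' methyl (C1) and not at the vinylogous methyl, and O-silylation of the cross-conjugated enolate gives the 2-silyloxy diene with the enol ether geometry untouched (kinetic silyl enol ether formation).

Step 2
Reactants: 2 (3E)-4-methoxy-2-(trimethylsilyloxy)penta-1,3-diene
Product: 3 (3E)-1-bromo-4-methoxypent-3-en-2-one
Conditions: NBS, THF, −78 → 0 °C; used without storage
Reagents that add atoms: N-bromosuccinimide, O=C1CCC(=O)N1Br
Why: Electrophilic halogenation of a silyl enol ether; bromine should add at the terminal CH2 because the resulting cation is stabilised by both the silyloxy and the methoxy oxygen, and loss of the silyl group restores the enone.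

Step 3
Reactants: 4 methyl 2,6-dihydroxy-4-methylbenzoate (slight excess); 3 (3E)-1-bromo-4-methoxypent-3-en-2-one
Product: 5 methyl 2-hydroxy-6-{[(3E)-4-methoxy-2-oxopent-3-en-1-yl]oxy}-4-methylbenzoate
Conditions: K2CO3, acetone, rt
Reagents that add atoms: none
Why: Williamson ether synthesis on a reactive α-bromo ketone; after the first alkylation the remaining phenol is locked in a hydrogen bond to the ester and is much less nucleophilic, so monoalkylation should dominate, and the weak base at room temperature should not enolise the product towards the ester.

Step 4
Reactants: 6 methyl 2,2-dimethoxyacetate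
Product: 7 2,2-dimethoxyacetic acid
Conditions: NaOH, MeOH/H2O, rt; then aq. HCl to pH 2, 0 °C, extraction
Reagents that add atoms: sodium hydroxide, [Na+].[OH-]
Why: Ester saponification; the acetal is inert to base, and the adjacent carboxyl group destabilises the oxocarbenium ion, so the acetal should survive the brief cold acidification.

Step 5
Reactants: 7 2,2-dimethoxyacetic acid
Product: 8 1-(2,2-dimethoxyacetyl)-1H-benzotriazole
Conditions: 1H-benzotriazole, DCC, CH2Cl2, 0 °C → rt
Reagents that add atoms: 1H-benzotriazole, c1ccc2[nH]nnc2c1
Why: Carbodiimide-mediated N-acylation of benzotriazole under neutral conditions, giving a storable acyl donor reactive enough for magnesium enolates.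

Step 6
Reactants: 5 methyl 2-hydroxy-6-{[(3E)-4-methoxy-2-oxopent-3-en-1-yl]oxy}-4-methylbenzoate; 8 1-(2,2-dimethoxyacetyl)-1H-benzotriazole
Product: 10 methyl 2-[2-(dimethoxymethyl)-6-hydroxy-4-methoxyphenoxy]-6-hydroxy-4-methylbenzoate, via 2-aryloxy-1,3-diketone 9 (not isolated)
Conditions: MgBr2·OEt2, iPr2NEt, CH2Cl2, 0 °C → rt; solvent exchange to MeCN; DBU, 60 °C
Reagents that add atoms: none
Why: MgBr2 binds the B6 carbonyl and the aryloxy oxygen and holds the ring A phenol as a magnesium phenoxide that deactivates the neighbouring ester, so iPr2NEt removes a B1 proton and the magnesium enolate is C-acylated by 8 to diketone 9 with loss of benzotriazole, which is a soft-enolisation Claisen acylation of a ketone with an N-acylbenzotriazole. DBU then removes a proton from the B3 methyl through the B4=B5–B6=O vinylogous system, and the dienolate carbon adds to the B2 ketone, which its two α-methoxy groups make the most electrophilic carbonyl of the chain; the closest known reaction is the base-induced aldol cyclodehydration of 1,3,5-tricarbonyl chains and their enol ethers to resorcinols. Ring B closes by a 6-(enolendo)-exo-trig aldol, which is possible because the E enol ether holds B3 cis to the B6 carbonyl. Loss of water across B2–B3 and enolisation of the B6 ketone aromatise the ring irreversibly and leave B6 as the only free ring B phenol. No stereocenter is formed, since B1 of 9 ends as an sp2 carbon. Acylation at B1 and not at B3 rests on chelation and on the inductive effect of the aryloxy group; Dieckmann attack of the B1 enolate on the ring A ester is outrun by the far more electrophilic acylbenzotriazole, and after acylation it could only give a non-enolisable adduct that reverts. Only one six-membered aldol is open, because B4 is fixed as an enol ether and the acetal carbon is not a useful enolate donor.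

Step 7
Reactants: 10 methyl 2-[2-(dimethoxymethyl)-6-hydroxy-4-methoxyphenoxy]-6-hydroxy-4-methylbenzoate; 11 1-bromo-3-methylbut-2-ene
Product: 12 methyl 2-{2-(dimethoxymethyl)-4-methoxy-6-[(3-methylbut-2-en-1-yl)oxy]phenoxy}-6-hydroxy-4-methylbenzoate
Conditions: K2CO3, acetone, rt (11 in 1.05 equiv)
Reagents that add atoms: none
Why: Williamson alkylation; the B6 phenol is a normal phenol whereas the ring A phenol is chelated to the ester and is deprotonated and alkylated far more slowly, so one equivalent of bromide should go to B6, and the acetal is inert to base.

Step 8
Reactants: 12 methyl 2-{2-(dimethoxymethyl)-4-methoxy-6-[(3-methylbut-2-en-1-yl)oxy]phenoxy}-6-hydroxy-4-methylbenzoate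
Product: 13 methyl 2-{2-formyl-4-methoxy-6-[(3-methylbut-2-en-1-yl)oxy]phenoxy}-6-hydroxy-4-methylbenzoate
Conditions: 1 M aq. HCl, THF, 0 °C → rt, short reaction time
Reagents that add atoms: water, O
Why: Acid hydrolysis of an electron-rich aryl dimethyl acetal, which ionises readily at a benzylic position and should cleave well before the prenyl ether or the ester is affected.

Step 9
Reactants: 13 methyl 2-{2-formyl-4-methoxy-6-[(3-methylbut-2-en-1-yl)oxy]phenoxy}-6-hydroxy-4-methylbenzoate
Product: 14 methyl 2-hydroxy-6-{2-(hydroxymethyl)-4-methoxy-6-[(3-methylbut-2-en-1-yl)oxy]phenoxy}-4-methylbenzoate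
Conditions: NaBH4, MeOH, 0 °C
Reagents that add atoms: none
Why: Chemoselective borohydride reduction of an aldehyde; the hindered, phenol-conjugated methyl ester and the prenyl alkene are not reduced under these conditions.

**Compound list**

1 | (3E)-4-methoxypent-3-en-2-one | CC(=O)/C=C(\C)OC | starting material
2 | (3E)-4-methoxy-2-(trimethylsilyloxy)penta-1,3-diene | C=C(O[Si](C)(C)C)/C=C(\C)OC | intermediate
3 | (3E)-1-bromo-4-methoxypent-3-en-2-one | BrCC(=O)/C=C(\C)OC | intermediate
4 | methyl 2,6-dihydroxy-4-methylbenzoate | COC(=O)c1c(O)cc(C)cc1O | starting material
5 | methyl 2-hydroxy-6-{[(3E)-4-methoxy-2-oxopent-3-en-1-yl]oxy}-4-methylbenzoate | COC(=O)c1c(O)cc(C)cc1OCC(=O)/C=C(\C)OC | intermediate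
6 | methyl 2,2-dimethoxyacetate | COC(=O)C(OC)OC | starting material
7 | 2,2-dimethoxyacetic acid | OC(=O)C(OC)OC | intermediate
8 | 1-(2,2-dimethoxyacetyl)-1H-benzotriazole | COC(OC)C(=O)n1nnc2ccccc12 | intermediate
9 | methyl 2-hydroxy-4-methyl-6-{[(5E)-1,1,6-trimethoxy-2,4-dioxohept-5-en-3-yl]oxy}benzoate (racemic at C3, largely enolised; not isolated) | COC(=O)c1c(O)cc(C)cc1OC(C(=O)C(OC)OC)C(=O)/C=C(\C)OC | intermediate
10 | methyl 2-[2-(dimethoxymethyl)-6-hydroxy-4-methoxyphenoxy]-6-hydroxy-4-methylbenzoate | COC(=O)c1c(O)cc(C)cc1Oc1c(C(OC)OC)cc(OC)cc1O | intermediate
11 | 1-bromo-3-methylbut-2-ene (prenyl bromide) | CC(C)=CCBr | starting material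
12 | methyl 2-{2-(dimethoxymethyl)-4-methoxy-6-[(3-methylbut-2-en-1-yl)oxy]phenoxy}-6-hydroxy-4-methylbenzoate | COC(=O)c1c(O)cc(C)cc1Oc1c(C(OC)OC)cc(OC)cc1OCC=C(C)C | intermediate
13 | methyl 2-{2-formyl-4-methoxy-6-[(3-methylbut-2-en-1-yl)oxy]phenoxy}-6-hydroxy-4-methylbenzoate | COC(=O)c1c(O)cc(C)cc1Oc1c(C=O)cc(OC)cc1OCC=C(C)C | intermediate
14 | methyl 2-hydroxy-6-{2-(hydroxymethyl)-4-methoxy-6-[(3-methylbut-2-en-1-yl)oxy]phenoxy}-4-methylbenzoate | COC(=O)c1c(O)cc(C)cc1Oc1c(CO)cc(OC)cc1OCC=C(C)C | target

**Step count and risk**

Total step count: 9. Longest linear sequence: 7 steps (steps 1, 2, 3, 6, 7, 8, 9). The acyl donor branch (steps 4 and 5) joins at step 6.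

Step 6 (key step).
- What may go wrong: three processes are most likely to divert it. Ring closure may occur through the enol oxygen of the diketone onto the methoxy-bearing carbon B4 with loss of methanol (a pyranone-forming addition–elimination), in place of the carbon–carbon aldol. The B3 methyl may be deprotonated too slowly, because the diketone rests as its unreactive B1 enolate. In the first stage, enolisation of the vinylogous ester may be incomplete, or acylation may go to oxygen (enolate or ring A phenoxide). A phenolic ester formed that way would be cleaved by brief methanolysis.
- Fallback: it sets out from 5 and comes back at 10, using the unmasked polyketone. Dilute aqueous HCl in THF would hydrolyse the enol ether of 5 to methyl 2-(2,4-dioxopentyloxy)-6-hydroxy-4-methylbenzoate F1. Its polyanion (excess LiN(iPr)2, THF, −78 → 0 °C) would be acylated by ester 6 at a terminal carbon to give methyl 2-(7,7-dimethoxy-2,4,6-trioxoheptyloxy)-6-hydroxy-4-methylbenzoate F2. Acylation at the other terminus would lead to the same ring after closure. Aqueous KOH would then bring about the classical triketone aldol cyclodehydration to the resorcinol methyl 2-[2-(dimethoxymethyl)-4,6-dihydroxyphenoxy]-6-hydroxy-4-methylbenzoate F3. One equivalent of iodomethane with K2CO3 is expected to methylate the unhindered B4 hydroxyl in preference to the flanked B6 and the chelated A2 hydroxyls, giving 10. The price is a less secure differentiation of the ring B oxygens and a separation.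

Step 2.
- What may go wrong: bromination may take place a second time or at the vinylic carbon, and the labile bromo enone may lose hydrogen bromide or hydrolyse at the enol ether on handling.
- Fallback: it sets out from 4 and comes back at 5 without any halo enone. Alkylation of 4 with 2-bromo-N-methoxy-N-methylacetamide (K2CO3, acetone) would give methyl 2-hydroxy-6-{2-[methoxy(methyl)amino]-2-oxoethoxy}-4-methylbenzoate F4. Excess 1-propynylmagnesium bromide (THF, 0 °C) would convert the Weinreb amide into the ynone methyl 2-hydroxy-4-methyl-6-(2-oxopent-3-ynyloxy)benzoate F5, with the ester protected as its magnesium phenoxide chelate. Conjugate addition of methanol (NaOMe, MeOH, 0 °C) under thermodynamic control should give the E β-methoxy enone 5.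

Step 3.
- What may go wrong: both phenols of 4 may be alkylated, or the base may induce attack of the ketone enolate on the neighbouring ester.
- Fallback: it sets out from 2 and 4 and comes back at 5 under neutral conditions. Rubottom oxidation of 2 (mCPBA, CH2Cl2, −20 °C, then mild aqueous desilylation) would give (3E)-1-hydroxy-4-methoxypent-3-en-2-one F6. Mitsunobu coupling of F6 with 4 (PPh3, DIAD, THF, 0 °C) would form the ether. The second, chelated phenol is a poor Mitsunobu partner and no enolate is generated.

Step 7.
- What may go wrong: the chelated ring A phenol may be alkylated as well, or the electron-rich phenoxide may be C-prenylated at B5.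
- Fallback: it sets out from 10 and comes back at 12. A Mitsunobu etherification with 3-methylbut-2-en-1-ol (PPh3, DIAD, THF, 0 °C) activates the alcohol instead of generating a phenoxide, discriminates strongly against the hydrogen-bonded phenol, and does not alkylate carbon. It makes no new compound (F0).

**Further compounds**

F1 | step 6 | methyl 2-(2,4-dioxopentyloxy)-6-hydroxy-4-methylbenzoate | COC(=O)c1c(O)cc(C)cc1OCC(=O)CC(C)=O
F2 | step 6 | methyl 2-(7,7-dimethoxy-2,4,6-trioxoheptyloxy)-6-hydroxy-4-methylbenzoate | COC(=O)c1c(O)cc(C)cc1OCC(=O)CC(=O)CC(=O)C(OC)OC
F3 | step 6 | methyl 2-[2-(dimethoxymethyl)-4,6-dihydroxyphenoxy]-6-hydroxy-4-methylbenzoate | COC(=O)c1c(O)cc(C)cc1Oc1c(C(OC)OC)cc(O)cc1O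
F4 | step 2 | methyl 2-hydroxy-6-{2-[methoxy(methyl)amino]-2-oxoethoxy}-4-methylbenzoate | COC(=O)c1c(O)cc(C)cc1OCC(=O)N(C)OC
F5 | step 2 | methyl 2-hydroxy-4-methyl-6-(2-oxopent-3-ynyloxy)benzoate | COC(=O)c1c(O)cc(C)cc1OCC(=O)C#CC
F6 | step 3 | (3E)-1-hydroxy-4-methoxypent-3-en-2-one | OCC(=O)/C=C(\C)OC
F0 | step 7 | none | none
A1 | alternative 1 | methyl 2-{2-[(tert-butyldimethylsilyloxy)methyl]-4-methoxy-6-(3-methylbut-2-enyloxy)phenoxy}-6-hydroxy-4-methylbenzoate | COC(=O)c1c(O)cc(C)cc1Oc1c(CO[Si](C)(C)C(C)(C)C)cc(OC)cc1OCC=C(C)C
A2 | alternative 1 | methyl 3-{2-[(tert-butyldimethylsilyloxy)methyl]-4-methoxy-6-(3-methylbut-2-enyloxy)phenoxy}prop-2-ynoate | COC(=O)C#COc1c(CO[Si](C)(C)C(C)(C)C)cc(OC)cc1OCC=C(C)C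
A3 | alternative 1 | 1,1-bis(trimethylsilyloxy)-3-methylbuta-1,3-diene | C=C(C)C=C(O[Si](C)(C)C)O[Si](C)(C)C
A4 | alternative 1 | 2-[(tert-butyldimethylsilyloxy)methyl]-4-methoxy-6-(3-methylbut-2-enyloxy)phenol | Oc1c(CO[Si](C)(C)C(C)(C)C)cc(OC)cc1OCC=C(C)C
A5 | alternative 2 | 2-{2-[(tert-butyldimethylsilyloxy)methyl]-4-methoxy-6-(3-methylbut-2-enyloxy)phenoxy}-6-(methoxymethoxy)-4-methylbenzoic acid | COCOc1cc(C)cc(Oc2c(CO[Si](C)(C)C(C)(C)C)cc(OC)cc2OCC=C(C)C)c1C(=O)O
A6 | alternative 2 | 3-(methoxymethoxy)-5-methyl-2-(trimethylsilyl)phenyl trifluoromethanesulfonate | COCOc1cc(C)cc(OS(=O)(=O)C(F)(F)F)c1[Si](C)(C)C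
A7 | alternative 2 | carbon dioxide | O=C=O
A8 | alternative 3 | methyl 2-{2-[(tert-butyldimethylsilyloxy)methyl]-6-hydroxy-4-methoxyphenoxy}-6-(methoxymethoxy)-4-methylbenzoate | COC(=O)c1c(OCOC)cc(C)cc1Oc1c(CO[Si](C)(C)C(C)(C)C)cc(OC)cc1O
A9 | alternative 3 | methyl 2-{[(1E)-2-[(tert-butyldimethylsilyloxy)methyl]-4-diazo-3-oxobut-1-en-1-yl]oxy}-6-(methoxymethoxy)-4-methylbenzoate | COC(=O)c1c(OCOC)cc(C)cc1O/C=C(\CO[Si](C)(C)C(C)(C)C)C(=O)C=[N+]=[N-]
A10 | alternative 3 | methoxyethyne | COC#C
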